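## Retrosynthetic overview

1. Target ⇐ reductive removal of a camphorsultam auxiliary from a 3-acyl-2,3-dihydrobenzofuran (C3–C(=O)N becomes C3–CH2OH).
2. Dihydrofuran ring ⇐ one-pot oxidative cross-coupling of an N-sinapoyl sultam with dihydroconiferyl alcohol, as in lignan biosynthesis: phenoxyl radical C8–C5′ coupling, re-aromatisation, then phenol addition to the p-quinone methide (O–C7). Here C7/C8 are the benzylic and α carbons of the sinapoyl chain and C5′ is the ring carbon ortho to the phenol OH of the partner.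
3. The saturated 3-hydroxypropyl arm is brought in with the phenol partner, so no later alkene reduction is needed.
4. C3 is set by the sultam during the radical coupling; C2 follows as trans in the quinone methide closure.
5. N-sinapoyl sultam ⇐ methyl sinapate + (1R)-(+)-2,10-camphorsultam. Both benzene rings are bought; the only ring formed is the dihydrofuran ring, in step 2.

Assumption: the sultam-bound radical reacts on the same face as N-enoyl sultams do in non-chelated additions (Cα-re for the (2R)-sultam, hence Cα-si for the (2S)-sultam used here); if the sense proves opposite, the equally available enantiomeric sultam is used with no other change.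

## Route

Step 1
Reactants: 1 methyl (E)-sinapate; 2 (1R)-(+)-2,10-camphorsultam
Product: 6 (2S)-N-[(E)-sinapoyl]bornane-10,2-sultam, via dimethylaluminium sultam amide 3 (not isolated), via dimethylaluminium phenoxide of methyl sinapate 4 (not isolated), via dimethylaluminium phenoxide of the acyl sultam 5 (not isolated)
Conditions: 2 (1.2 equiv) + AlMe3 (1.2 equiv), toluene, rt, 30 min; 1 (1.0 equiv) + AlMe3 (1.1 equiv), toluene, 0 °C; combine, 80 °C, 16 h; then 1 M HCl, 0 °C
Reagents that add atoms: none
Why: Weinreb-type aluminium amide aminolysis of a methyl ester, in which the N–AlMe2 sultam acylates while the phenol is masked in situ as its aluminium phenoxide, so no protecting group is needed; the E alkene and the sultam stereocentres are untouched and no new stereocentre is formed.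

Step 2
Reactants: 6 (2S)-N-[(E)-sinapoyl]bornane-10,2-sultam; 7 dihydroconiferyl alcohol
Product: 12 (2S)-N-{[(2S,3S)-2-(4-hydroxy-3,5-dimethoxyphenyl)-5-(3-hydroxypropyl)-7-methoxy-2,3-dihydrobenzofuran-3-yl]carbonyl}bornane-10,2-sultam (2,3-trans), via sinapoyl sultam phenoxyl radical 8 (not isolated), via dihydroconiferyl phenoxyl radical 9 (not isolated), via quinone methide dienone adduct 10 (not isolated), via hydroxyaryl quinone methide 11 (not isolated)
Conditions: 6 (1.0 equiv), 7 (4 equiv), Ag2O (1.3 equiv, four portions), CH2Cl2, rt, dark, 12–16 h; filter through Celite; chromatography (removes the minor 2R,3R diastereomer, recovers excess 7)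
Reagents that add atoms: none
Why: Proposed new method: Ag2O oxidises both phenols to phenoxyl radicals; the persistent sinapoyl radical (ortho positions blocked, 8–8 self-coupling slowed by two bulky sultams) couples through C8 with C5′ of the transient guaiacyl radical of 7, the dienone re-aromatises and its phenol adds to the p-quinone methide; the sultam in its s-cis, C=O/SO2-anti conformation leaves the Cα-si face open so C3 is formed S, and the ring closure places the aryl group trans so C2 is S; the closest known reactions are the Ag2O 8–5 dehydrodimerisation of ferulic acid derivatives carrying camphorsultam and the oxidative cross-coupling of monolignols with non-conjugated guaiacyl phenols.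

Step 3
Reactants: 12 (2S)-N-{[(2S,3S)-2-(4-hydroxy-3,5-dimethoxyphenyl)-5-(3-hydroxypropyl)-7-methoxy-2,3-dihydrobenzofuran-3-yl]carbonyl}bornane-10,2-sultam
Product: 14 4-[(2S,3R)-3-(hydroxymethyl)-5-(3-hydroxypropyl)-7-methoxy-2,3-dihydrobenzofuran-2-yl]-2,6-dimethoxyphenol (target), via dihydrobenzofuran-3-carbaldehyde 13 (not isolated)
Conditions: LiBH4 (5 equiv), THF, 0 °C to rt, 3 h; then 1 M HCl to pH 5–6 at 0 °C; chromatography (sultam 2 recovered)
Reagents that add atoms: none
Why: Reductive cleavage of an N-acyl sultam (acyl substitution by hydride to the aldehyde, then reduction to the primary alcohol) is faster than α-deprotonation, so C2 and C3 are not touched; the C3 descriptor changes from S to R only because CH2OH ranks below C2 whereas C(=O)N ranked above it.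

## Compound list

1 | methyl (E)-sinapate, methyl (2E)-3-(4-hydroxy-3,5-dimethoxyphenyl)prop-2-enoate (catalogue compound; also one esterification from sinapic acid) | COC(=O)/C=C/c1cc(OC)c(O)c(OC)c1 | starting material
2 | (1R)-(+)-2,10-camphorsultam, (2S)-bornane-10,2-sultam, (3aR,6S,7aS) | CC1(C)[C@H]2CC[C@@]13CS(=O)(=O)N[C@H]3C2 | starting material
3 | N-dimethylaluminium amide of 2 | CC1(C)[C@H]2CC[C@@]13CS(=O)(=O)N([Al](C)C)[C@H]3C2 | intermediate
4 | O-dimethylaluminium phenoxide of 1 | COC(=O)/C=C/c1cc(OC)c(O[Al](C)C)c(OC)c1 | intermediate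
5 | O-dimethylaluminium phenoxide of 6 | CC1(C)[C@H]2CC[C@@]13CS(=O)(=O)N(C(=O)/C=C/c4cc(OC)c(O[Al](C)C)c(OC)c4)[C@H]3C2 | intermediate
6 | (2S)-N-[(2E)-3-(4-hydroxy-3,5-dimethoxyphenyl)prop-2-enoyl]bornane-10,2-sultam | CC1(C)[C@H]2CC[C@@]13CS(=O)(=O)N(C(=O)/C=C/c4cc(OC)c(O)c(OC)c4)[C@H]3C2 | intermediate
7 | dihydroconiferyl alcohol, 4-(3-hydroxypropyl)-2-methoxyphenol | COc1cc(CCCO)ccc1O | starting material
8 | phenoxyl radical of 6 | CC1(C)[C@H]2CC[C@@]13CS(=O)(=O)N(C(=O)/C=C/c4cc(OC)c([O])c(OC)c4)[C@H]3C2 | intermediate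
9 | phenoxyl radical of 7 | COc1cc(CCCO)ccc1[O] | intermediate
10 | C8–C5′ coupling adduct, p-quinone methide joined at C8 (R) to a 6-oxocyclohexa-2,4-dienyl ring; C5′ configuration undefined, lost on tautomerisation | CC1(C)[C@H]2CC[C@@]13CS(=O)(=O)N(C(=O)[C@H](C=C4C=C(OC)C(=O)C(OC)=C4)C5C=C(CCCO)C=C(OC)C5=O)[C@H]3C2 | intermediate
11 | re-aromatised p-quinone methide with a 2-hydroxy-3-methoxy-5-(3-hydroxypropyl)phenyl group at C8 (R) | CC1(C)[C@H]2CC[C@@]13CS(=O)(=O)N(C(=O)[C@H](C=C4C=C(OC)C(=O)C(OC)=C4)c5cc(CCCO)cc(OC)c5O)[C@H]3C2 | intermediate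
12 | (2S)-N-{[(2S,3S)-2-(4-hydroxy-3,5-dimethoxyphenyl)-5-(3-hydroxypropyl)-7-methoxy-2,3-dihydrobenzofuran-3-yl]carbonyl}bornane-10,2-sultam, 2,3-trans | CC1(C)[C@H]2CC[C@@]13CS(=O)(=O)N(C(=O)[C@H]4c5cc(CCCO)cc(OC)c5O[C@@H]4c6cc(OC)c(O)c(OC)c6)[C@H]3C2 | intermediate
13 | (2S,3S)-2-(4-hydroxy-3,5-dimethoxyphenyl)-5-(3-hydroxypropyl)-7-methoxy-2,3-dihydrobenzofuran-3-carbaldehyde | COc1cc([C@H]2Oc3c(OC)cc(CCCO)cc3[C@@H]2C=O)cc(OC)c1O | intermediate
14 | 4-[(2S,3R)-3-(hydroxymethyl)-5-(3-hydroxypropyl)-7-methoxy-2,3-dihydrobenzofuran-2-yl]-2,6-dimethoxyphenol, 2,3-trans | COc1cc([C@H]2Oc3c(OC)cc(CCCO)cc3[C@@H]2CO)cc(OC)c1O | target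

## Step count and risk

Total steps: 3. Longest linear sequence: 3 (1 → 6 → 12 → 14).

Steps most likely to fail, in order of risk:

**Step 2 (cross-coupling).** The risks are self-coupling of 6 (8–8, 8–O–4), 8–O–4 instead of 8–5 cross-coupling, and modest facial selectivity. The fallback sets out from 1 and 7 and comes back at 14; it drops the auxiliary and takes the stereochemistry from a resolution. Methyl sinapate 1 and 7 (excess) are cross-coupled with Ag2O in CH2Cl2/acetone; the small ester is the better-precedented sinapate partner for 8–5 cross-coupling with guaiacyl phenols. This gives the racemic trans ester, that is methyl (2S,3S)-2-(4-hydroxy-3,5-dimethoxyphenyl)-5-(3-hydroxypropyl)-7-methoxy-2,3-dihydrobenzofuran-3-carboxylate F4 together with its (2R,3R) enantiomer F5. LiBH4 in THF/MeOH reduces both esters to 14 and its (2R,3S) enantiomer F6. Preparative HPLC on a cellulose tris(3,5-dimethylphenylcarbamate) phase then delivers 14.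

**Step 1 (ester aminolysis).** The aluminium phenoxide makes the cinnamate a poor electrophile, so aminolysis may stall. The fallback sets out from 2 and comes back at 6; it builds the C7=C8 bond instead of the N–C(=O) bond. Sultam 2 is deprotonated with NaH in THF and acylated with bromoacetyl bromide to (2S)-N-(bromoacetyl)bornane-10,2-sultam F1. Michaelis–Arbuzov reaction with P(OEt)3 at 110 °C gives (2S)-N-[(diethoxyphosphoryl)acetyl]bornane-10,2-sultam F2. Horner–Wadsworth–Emmons olefination of syringaldehyde F3 with F2 (LiCl, DBU 2.5 equiv, MeCN, rt to 50 °C; the aldehyde reacts as its phenoxide) gives 6 as the E isomer.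

**Step 3 (auxiliary removal).** Hydride may attack at sulfur of the hindered α-branched acyl sultam, or the reaction may be slow enough for base-induced ring opening to compete. The fallback sets out from 12 and comes back at 14; it separates cleavage from reduction. LiOH/H2O2 in THF/H2O at 0 °C cleaves the auxiliary selectively at the exocyclic carbonyl to give (2S,3S)-2-(4-hydroxy-3,5-dimethoxyphenyl)-5-(3-hydroxypropyl)-7-methoxy-2,3-dihydrobenzofuran-3-carboxylic acid F7. BH3·SMe2 in THF (0 °C to rt, MeOH quench) then reduces the free acid to 14 under non-basic conditions.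

## Further compounds

F1 | step 1 | (2S)-N-(bromoacetyl)bornane-10,2-sultam | CC1(C)[C@H]2CC[C@@]13CS(=O)(=O)N(C(=O)CBr)[C@H]3C2
F2 | step 1 | (2S)-N-[(diethoxyphosphoryl)acetyl]bornane-10,2-sultam | CC1(C)[C@H]2CC[C@@]13CS(=O)(=O)N(C(=O)CP(=O)(OCC)OCC)[C@H]3C2
F3 | step 1 | syringaldehyde, 4-hydroxy-3,5-dimethoxybenzaldehyde | COc1cc(C=O)cc(OC)c1O
F4 | step 2 | methyl (2S,3S)-2-(4-hydroxy-3,5-dimethoxyphenyl)-5-(3-hydroxypropyl)-7-methoxy-2,3-dihydrobenzofuran-3-carboxylate | COC(=O)[C@H]1c2cc(CCCO)cc(OC)c2O[C@@H]1c3cc(OC)c(O)c(OC)c3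
F5 | step 2 | methyl (2R,3R)-2-(4-hydroxy-3,5-dimethoxyphenyl)-5-(3-hydroxypropyl)-7-methoxy-2,3-dihydrobenzofuran-3-carboxylate | COC(=O)[C@@H]1c2cc(CCCO)cc(OC)c2O[C@H]1c3cc(OC)c(O)c(OC)c3
F6 | step 2 | 4-[(2R,3S)-3-(hydroxymethyl)-5-(3-hydroxypropyl)-7-methoxy-2,3-dihydrobenzofuran-2-yl]-2,6-dimethoxyphenol, enantiomer of 14 | COc1cc([C@@H]2Oc3c(OC)cc(CCCO)cc3[C@H]2CO)cc(OC)c1O
F7 | step 3 | (2S,3S)-2-(4-hydroxy-3,5-dimethoxyphenyl)-5-(3-hydroxypropyl)-7-methoxy-2,3-dihydrobenzofuran-3-carboxylic acid | OC(=O)[C@H]1c2cc(CCCO)cc(OC)c2O[C@@H]1c3cc(OC)c(O)c(OC)c3
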